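**Plan**

- Ring numbering: C1 (C=O), C2 (OH), C3 (henicosyl chain), C4 (C=O), C5 (OMe), C6 (H). The retrosynthesis first removes the C2–O bond (epoxyquinone isomerisation, then epoxidation), takes the quinone back to a 4-methoxyphenol, and then cuts C1–C2, C3–C4 and C4–C5 together.
- Enabling feature: the para carbons C1 and C4 carry the oxygens that a chromium methoxycarbene carbon (C1) and one of its CO ligands (C4) supply. C3, beside C4, is where a terminal alkyne delivers its substituent, and C5(OMe)=C6(H) is a 2-methoxyvinyl group on the carbene carbon.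
- Forward: the carbene complex is built from Cr(CO)6, ethynyltrimethylsilane, MeOTf and methanol. The chain is joined beforehand by acetylide alkylation of 1-bromohenicosane to tricos-1-yne. Benzannulation of the two closes the only ring with the chain and both oxygens in place.
- (NH4)2Ce(NO3)6 oxidation, epoxidation of the chain-bearing double bond and acid isomerisation finish the hydroxyquinone.
- The target has no stereocentre. The epoxide is a racemic, cis-fused intermediate whose two centres vanish in the last step.

Key step: step 5

Remark: the epoxide intermediate is racemic and one enantiomer is drawn; in the SMILES of the arene–Cr(CO)3 intermediate the η6-bound metal fragment is written as a dot-joined component.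

**Route**

Step 1
Reactants: 1 hexacarbonylchromium; 2 ethynyltrimethylsilane
Product: 5 pentacarbonyl[1-methoxy-3-(trimethylsilyl)prop-2-yn-1-ylidene]chromium, via lithium (trimethylsilyl)acetylide 3 (not isolated), via acylchromate Li[(CO)5CrC(O)C≡CSiMe3] 4 (not isolated)
Conditions: n-BuLi, THF, −78 °C; Cr(CO)6, −78 → 0 °C; solvent exchange, MeOTf, CH2Cl2, 0 °C → rt
Reagents that add atoms: methyl trifluoromethanesulfonate, COS(=O)(=O)C(F)(F)F
Why: Fischer carbene synthesis, in which acetylide 3 adds to a carbonyl ligand of Cr(CO)6 to give acylchromate 4 and the hard electrophile MeOTf alkylates its oxygen, a sequence established for alkynyl(methoxy)carbene complexes of chromium.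

Step 2
Reactants: 5 pentacarbonyl[1-methoxy-3-(trimethylsilyl)prop-2-yn-1-ylidene]chromium
Product: 7 pentacarbonyl[(2E)-1,3-dimethoxyprop-2-en-1-ylidene]chromium, via ethynyl complex (CO)5Cr=C(OMe)C≡CH 6 (not isolated)
Conditions: MeOH (3 equiv), NaOMe (10 mol %), THF, −40 → 0 °C
Reagents that add atoms: methanol, CO
Why: Methoxide cleaves the activated alkynyl C–Si bond and then catalyses the Michael addition of methanol to the β-carbon of alkynylcarbene 6 (the known base-catalysed alcohol addition to alkynyl(alkoxy)carbene complexes), attack at the carbene carbon only exchanging methoxy for methoxy, and the push–pull enol ether should settle in the less hindered E geometry.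

Step 3
Reactants: 8 henicosan-1-ol
Product: 9 1-bromohenicosane
Conditions: CBr4, PPh3, CH2Cl2, 0 °C → rt
Reagents that add atoms: carbon tetrabromide, BrC(Br)(Br)Br
Why: Appel reaction, in which the alkoxyphosphonium ion of the primary alcohol is displaced by bromide in an SN2 step that is reliable for long unbranched chains.

Step 4
Reactants: 9 1-bromohenicosane
Product: 10 tricos-1-yne
Conditions: LiC≡CH·H2NCH2CH2NH2, DMSO/THF, 10 °C → rt
Reagents that add atoms: lithium acetylide–ethylenediamine complex, [Li]C#C.NCCN
Why: SN2 alkylation of lithium acetylide by an unhindered primary bromide in a dipolar aprotic medium, the standard chain extension to terminal alkynes.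

Step 5
Reactants: 7 pentacarbonyl[(2E)-1,3-dimethoxyprop-2-en-1-ylidene]chromium; 10 tricos-1-yne
Product: 12 2-henicosyl-4,6-dimethoxyphenol, via tricarbonyl(η6-phenol)chromium complex 11 (not isolated)
Conditions: 10 (1.5 equiv), THF (0.3 M), 50 °C, argon; then air, Et2O, daylight, rt
Reagents that add atoms: none
Why: Proposed new method: heating expels one cis CO from 7, alkyne 10 coordinates and inserts into the Cr=C bond with its chain-bearing carbon ending on chromium, and migration of a CO ligand to that carbon gives an η4-dienylketene. The closest known reaction type is the Dötz benzannulation of alkenyl(methoxy)carbene chromium complexes with terminal alkynes; a vinyl terminus carrying a methoxy donor has not been shown in it. The single ring closes by 6π electrocyclisation of the dienylketene between the ketene carbon and the methoxy-bearing vinyl carbon, and the resulting cyclohexadienone enolises to the phenol, held as Cr(CO)3 complex 11 until air and light strip the metal. No stereocentre is formed. The regiochemistry of insertion is secured by the steric contrast between H and the unbranched C21 chain of a terminal alkyne, which places the chain next to the CO-derived carbon. Six-membered phenol formation must outrun CO-free five-membered closure, which the donor methoxyl encourages, and it is favoured by chromium as the metal, the O-methyl carbene, an ether solvent, moderate temperature and a high concentration of excess alkyne.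

Step 6
Reactants: 12 2-henicosyl-4,6-dimethoxyphenol
Product: 13 2-henicosyl-6-methoxycyclohexa-2,5-diene-1,4-dione
Conditions: (NH4)2Ce(NO3)6 (2.2 equiv), MeCN/CH2Cl2/H2O, 0 °C
Reagents that add atoms: water, O
Why: Oxidative demethylation of a 4-methoxyphenol by (NH4)2Ce(NO3)6, in which two one-electron oxidations give a phenoxonium ion, water adds para to the hydroxyl and methanol is lost to give the para-quinone, while the 6-methoxy group is kept as a vinylogous ester.

Step 7
Reactants: 13 2-henicosyl-6-methoxycyclohexa-2,5-diene-1,4-dione
Product: 14 rac-(1S,6R)-1-henicosyl-3-methoxy-7-oxabicyclo[4.1.0]hept-3-ene-2,5-dione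
Conditions: 30% H2O2, Na2CO3, THF/MeOH/H2O, 0 °C
Reagents that add atoms: hydrogen peroxide, OO
Why: Weitz–Scheffer nucleophilic epoxidation, in which hydroperoxide adds to the unsubstituted carbon of the chain-bearing double bond (β to the carbonyl that the methoxy group does not deactivate) and the enolate closes on the O–O bond, setting both new stereocentres together as the racemic, necessarily cis-fused epoxide.

Step 8
Reactants: 14 rac-(1S,6R)-1-henicosyl-3-methoxy-7-oxabicyclo[4.1.0]hept-3-ene-2,5-dione
Product: 15 3-henicosyl-2-hydroxy-5-methoxycyclohexa-2,5-diene-1,4-dione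
Conditions: conc. H2SO4, 0 °C → rt, 15 min; then ice-water
Reagents that add atoms: none
Why: Acid-catalysed isomerisation of an epoxyquinone to a hydroxyquinone, known for 2-alkyl-2,3-epoxy-1,4-naphthoquinones, in which protonation opens the epoxide at the chain-bearing carbon and loss of the adjacent proton restores the quinone with the hydroxyl on the former CH carbon, erasing both stereocentres.

**Compound list**

1 | hexacarbonylchromium | O=C=[Cr](=C=O)(=C=O)(=C=O)(=C=O)=C=O | starting material
2 | ethynyltrimethylsilane | C[Si](C)(C)C#C | starting material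
3 | lithium (trimethylsilyl)acetylide (not isolated) | [Li]C#C[Si](C)(C)C | intermediate
4 | lithium pentacarbonyl[1-oxido-3-(trimethylsilyl)prop-2-yn-1-ylidene]chromate (not isolated) | [Li+].[O-]C(C#C[Si](C)(C)C)=[Cr](=C=O)(=C=O)(=C=O)(=C=O)=C=O | intermediate
5 | pentacarbonyl[1-methoxy-3-(trimethylsilyl)prop-2-yn-1-ylidene]chromium | COC(C#C[Si](C)(C)C)=[Cr](=C=O)(=C=O)(=C=O)(=C=O)=C=O | intermediate
6 | pentacarbonyl(1-methoxyprop-2-yn-1-ylidene)chromium (not isolated) | COC(C#C)=[Cr](=C=O)(=C=O)(=C=O)(=C=O)=C=O | intermediate
7 | pentacarbonyl[(2E)-1,3-dimethoxyprop-2-en-1-ylidene]chromium | CO/C=C/C(OC)=[Cr](=C=O)(=C=O)(=C=O)(=C=O)=C=O | intermediate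
8 | henicosan-1-ol | CCCCCCCCCCCCCCCCCCCCCO | starting material
9 | 1-bromohenicosane | CCCCCCCCCCCCCCCCCCCCCBr | intermediate
10 | tricos-1-yne | CCCCCCCCCCCCCCCCCCCCCC#C | intermediate
11 | tricarbonyl(η6-2-henicosyl-4,6-dimethoxyphenol)chromium (not isolated) | CCCCCCCCCCCCCCCCCCCCCc1cc(OC)cc(OC)c1O.O=C=[Cr](=C=O)=C=O | intermediate
12 | 2-henicosyl-4,6-dimethoxyphenol | CCCCCCCCCCCCCCCCCCCCCc1cc(OC)cc(OC)c1O | intermediate
13 | 2-henicosyl-6-methoxycyclohexa-2,5-diene-1,4-dione | CCCCCCCCCCCCCCCCCCCCCC1=CC(=O)C=C(OC)C1=O | intermediate
14 | rac-(1S,6R)-1-henicosyl-3-methoxy-7-oxabicyclo[4.1.0]hept-3-ene-2,5-dione (cis-fused, racemic, one enantiomer drawn) | CCCCCCCCCCCCCCCCCCCCC[C@]12O[C@H]1C(=O)C=C(OC)C2=O | intermediate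
15 | 3-henicosyl-2-hydroxy-5-methoxycyclohexa-2,5-diene-1,4-dione (CNP0317656.0) | CCCCCCCCCCCCCCCCCCCCCC1=C(O)C(=O)C=C(OC)C1=O | target

**Step count and risks**

Total step count: 8. Longest linear sequence: 6 steps (steps 1, 2, 5, 6, 7, 8; the chain branch, steps 3, 4, 5, 6, 7, 8, is equally long).

Steps most likely to fail:

1. Step 5, the one step beyond known chemistry. After alkyne insertion the electron-rich vinylcarbene may cyclise without taking up CO, giving five-membered carbocycles, or the alkyne may oligomerise at the metal, so that little phenol forms. The fallback uses known chemistry without chromium; it sets out from 1-bromohenicosane 9 and comes back at quinone 13, bypassing 12. Commercial 1-methoxy-2-(methoxymethoxy)benzene is lithiated ortho to the acetal oxygen (n-BuLi, TMEDA, Et2O, 0 °C) to give [3-methoxy-2-(methoxymethoxy)phenyl]lithium F1. Alkylation of this with 9 (THF/DMPU, 0 °C → rt) gives 1-henicosyl-3-methoxy-2-(methoxymethoxy)benzene F2. Acid methanolysis (HCl, MeOH, 50 °C) frees 2-henicosyl-6-methoxyphenol F3, and Teuber oxidation with (KSO3)2NO (KH2PO4, acetone/THF/H2O, rt) at the free para position gives 13. The ring is then bought and the chain is joined by an aryl–alkyl bond.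

2. Step 2. The transient ethynyl complex may oligomerise or lose the metal before methanol adds, methanol may add a second time to the enol ether, or the double-bond geometry may not converge. The fallback sets out from hexacarbonylchromium 1 and comes back at 7 by the dianion/acid chloride route to alkoxycarbene complexes. Reduction of 1 with KC8 (THF, −78 → 0 °C) gives dipotassium pentacarbonylchromate K2[Cr(CO)5] F4. Acylation with the known reagent (E)-3-methoxyacryloyl chloride at −78 °C gives potassium pentacarbonyl[(2E)-3-methoxy-1-oxidoprop-2-en-1-ylidene]chromate F5. O-Methylation with MeOTf (CH2Cl2, 0 °C) gives 7. No alkynyl complex is involved, and the E geometry arrives with the acid chloride.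

3. Step 7. Hydroperoxide or hydroxide may attack the methoxy-bearing carbon and displace methoxide, or alkaline peroxide may cleave the ring, and the epoxide may not survive isolation. The fallback sets out from quinone 13 and comes back at target 15, replacing steps 7 and 8. Thiele–Winter acetoxylation (Ac2O, cat. H2SO4, rt) adds acetate at the same unsubstituted carbon of the chain-bearing double bond and gives 3-henicosyl-5-methoxybenzene-1,2,4-triyl triacetate F6. Methanolysis (HCl, MeOH, N2, reflux) gives 3-henicosyl-5-methoxybenzene-1,2,4-triol F7, which air (or FeCl3) oxidises to 15.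

**Further compounds**

F1 | step 5 | [3-methoxy-2-(methoxymethoxy)phenyl]lithium | [Li]c1cccc(OC)c1OCOC
F2 | step 5 | 1-henicosyl-3-methoxy-2-(methoxymethoxy)benzene | CCCCCCCCCCCCCCCCCCCCCc1cccc(OC)c1OCOC
F3 | step 5 | 2-henicosyl-6-methoxyphenol | CCCCCCCCCCCCCCCCCCCCCc1cccc(OC)c1O
F4 | step 2 | dipotassium pentacarbonylchromate, K2[Cr(CO)5] | [K+].[K+].O=C=[Cr-2](=C=O)(=C=O)(=C=O)=C=O
F5 | step 2 | potassium pentacarbonyl[(2E)-3-methoxy-1-oxidoprop-2-en-1-ylidene]chromate | [K+].[O-]C(/C=C/OC)=[Cr](=C=O)(=C=O)(=C=O)(=C=O)=C=O
F6 | step 7 | 3-henicosyl-5-methoxybenzene-1,2,4-triyl triacetate | CCCCCCCCCCCCCCCCCCCCCc1c(OC(C)=O)c(OC)cc(OC(C)=O)c1OC(C)=O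
F7 | step 7 | 3-henicosyl-5-methoxybenzene-1,2,4-triol | CCCCCCCCCCCCCCCCCCCCCc1c(O)c(OC)cc(O)c1O
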